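The ketone is cut between the carbonyl carbon and its α‑methylene. This bond is made by a rhodium‑catalysed intermolecular hydroacylation: the formyl C–H of 2,4‑dihydroxy‑3,5‑diprenylbenzaldehyde adds across the vinyl group of 4‑acetoxystyrene with linear selectivity, creating the whole Ar–C(=O)–CH2–CH2–Ar′ bridge at the correct oxidation level in one atom‑economic operation. The step exploits the C2′ hydroxyl ortho to the carbonyl on the pentasubstituted resorcinol ring A: as a salicylaldehyde phenoxide it chelates rhodium and suppresses decarbonylation. The aldehyde arises from 2,4‑dihydroxybenzaldehyde by diiodination at C3/C5, MOM protection, double Stille prenylation and MOM removal.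

Key step: step 5

Remark: the target has no stereocentre and no stereogenic double bond (each alkene carries two methyl groups on one carbon), so it is achiral and no stereocontrol is needed.

**Step 1**
Reactants: 1 2,4‑dihydroxybenzaldehyde
Product: 2 2,4‑dihydroxy‑3,5‑diiodobenzaldehyde
Conditions: ICl (2.2 equiv), AcOH, rt
Reagents that add atoms: iodine monochloride, ClI
Why: Electrophilic aromatic iodination, in which C3 and C5 are the only ring positions ortho or para to both hydroxyl groups while C6 is meta to both, so two equivalents of ICl should give the 3,5‑diiodide.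

**Step 2**
Reactants: 2 2,4‑dihydroxy‑3,5‑diiodobenzaldehyde
Product: 3 3,5‑diiodo‑2,4‑bis(methoxymethoxy)benzaldehyde
Conditions: NaH (2.5 equiv), MOMCl (2.5 equiv), DMF, 0 °C to rt
Reagents that add atoms: chloromethyl methyl ether, COCCl
Why: Williamson‑type O‑alkylation of both sodium phenoxides, which masks the acidic phenols that would otherwise protodestannylate the allylstannane and slow oxidative addition in step 3.

**Step 3**
Reactants: 3 3,5‑diiodo‑2,4‑bis(methoxymethoxy)benzaldehyde; 4 tributyl(3‑methylbut‑2‑en‑1‑yl)stannane (2.6 equiv)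
Product: 5 2,4‑bis(methoxymethoxy)‑3,5‑bis(3‑methylbut‑2‑en‑1‑yl)benzaldehyde
Conditions: Pd(PPh3)4 (10 mol %), DMF, 90 °C
Reagents that add atoms: none
Why: Twofold Stille cross‑coupling of the aryl iodides, in which the allyl–palladium intermediate should reductively eliminate at its unhindered CH2 terminus and so give linear prenyl groups rather than 1,1‑dimethylallyl isomers.

**Step 4**
Reactants: 5 2,4‑bis(methoxymethoxy)‑3,5‑bis(3‑methylbut‑2‑en‑1‑yl)benzaldehyde
Product: 6 2,4‑dihydroxy‑3,5‑bis(3‑methylbut‑2‑en‑1‑yl)benzaldehyde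
Conditions: 3 M aq. HCl, MeOH, 40 °C, short reaction time
Reagents that add atoms: none
Why: Acid‑catalysed methanolysis of the two aryl MOM acetals, kept mild and short so that the prenyl alkenes are not protonated and no chroman forms.

**Step 5**
Reactants: 6 2,4‑dihydroxy‑3,5‑bis(3‑methylbut‑2‑en‑1‑yl)benzaldehyde; 7 4‑ethenylphenyl acetate (4‑acetoxystyrene, 1.3 equiv)
Product: 9 Gancaonin J, via 4‑O‑acetylgancaonin J 8 (not isolated)
Conditions: [Rh(cod)OMe]2 (2.5 mol %), BINOL‑derived phosphoramidite ligand (10 mol %), K3PO4 (10 mol %), 1,4‑dioxane, 70 °C; then K2CO3 (2 equiv), MeOH, rt; 1 M HCl work‑up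
Reagents that add atoms: none
Why: Rh‑catalysed intermolecular alkene hydroacylation of a salicylaldehyde: the C2 phenoxide binds Rh(I), oxidative addition of the formyl C–H gives a five‑membered O,C‑chelated acyl–Rh(III) hydride that resists decarbonylation, the vinyl group of 7 inserts into Rh–H, and C–C reductive elimination from the primary alkyl forms the C(=O)–CH2 bond. The closest known reaction type is the chelation‑assisted, linear‑selective Rh‑catalysed hydroacylation of terminal alkenes with salicylaldehydes. No ring is closed and no stereocentre is formed. The step needs linear over branched regioselectivity, which should follow because hydride insertion is reversible and reductive elimination from the unhindered primary alkyl is faster than from the benzylic one at a bulky monodentate ligand. It also needs chemoselectivity for the monosubstituted styrene over the two trisubstituted prenyl alkenes, which insert far more slowly and, sitting at C3 and C5, cannot reach the acyl–rhodium centre intramolecularly. The acetate keeps the styrene partner stable and is removed in the same flask by base‑mediated methanolysis, which should give the target.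

**Compound list**
1 | 2,4‑dihydroxybenzaldehyde | O=Cc1ccc(O)cc1O | starting material
2 | 2,4‑dihydroxy‑3,5‑diiodobenzaldehyde | O=Cc1cc(I)c(O)c(I)c1O | intermediate
3 | 3,5‑diiodo‑2,4‑bis(methoxymethoxy)benzaldehyde | O=Cc1cc(I)c(OCOC)c(I)c1OCOC | intermediate
4 | tributyl(3‑methylbut‑2‑en‑1‑yl)stannane | CCCC[Sn](CCCC)(CCCC)CC=C(C)C | starting material
5 | 2,4‑bis(methoxymethoxy)‑3,5‑bis(3‑methylbut‑2‑en‑1‑yl)benzaldehyde | O=Cc1cc(CC=C(C)C)c(OCOC)c(CC=C(C)C)c1OCOC | intermediate
6 | 2,4‑dihydroxy‑3,5‑bis(3‑methylbut‑2‑en‑1‑yl)benzaldehyde | O=Cc1cc(CC=C(C)C)c(O)c(CC=C(C)C)c1O | intermediate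
7 | 4‑ethenylphenyl acetate (4‑acetoxystyrene) | C=Cc1ccc(OC(C)=O)cc1 | starting material
8 | 4‑{3‑[2,4‑dihydroxy‑3,5‑bis(3‑methylbut‑2‑en‑1‑yl)phenyl]‑3‑oxopropyl}phenyl acetate (4‑O‑acetylgancaonin J) | CC(=O)Oc1ccc(CCC(=O)c2cc(CC=C(C)C)c(O)c(CC=C(C)C)c2O)cc1 | intermediate (not isolated)
9 | Gancaonin J, 1‑[2,4‑dihydroxy‑3,5‑bis(3‑methylbut‑2‑en‑1‑yl)phenyl]‑3‑(4‑hydroxyphenyl)propan‑1‑one | CC(C)=CCc1cc(C(=O)CCc2ccc(O)cc2)c(O)c(CC=C(C)C)c1O | target

**Step count**
Total steps: 5. Longest linear sequence: 5 steps (from 1).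

**Steps most likely to fail**

Step 5 (key step). The styrene may insert with the opposite regiochemistry and lead to the branched α‑aryl ketone. The acyl–rhodium hydride may decarbonylate, the more acidic C4 phenoxide may sequester the catalyst, or the styrene may polymerise. The fallback sets out from 5 and comes back at 9; it makes the same C(=O)–CH2 bond by carbonyl addition instead of C–H activation. Commercial 4‑(2‑bromoethyl)phenol (Oc1ccc(CCBr)cc1) would be protected (MOMCl, i‑Pr2NEt, CH2Cl2, 0 °C) as 1‑(2‑bromoethyl)‑4‑(methoxymethoxy)benzene F1. Magnesium in THF would convert this into {2‑[4‑(methoxymethoxy)phenyl]ethyl}magnesium bromide F2. Addition of the Grignard reagent to the protected aldehyde 5 (THF, −78 to 0 °C) should give racemic 1‑[2,4‑bis(methoxymethoxy)‑3,5‑bis(3‑methylbut‑2‑en‑1‑yl)phenyl]‑3‑[4‑(methoxymethoxy)phenyl]propan‑1‑ol F3. Dess–Martin oxidation (NaHCO3, CH2Cl2) should give 1‑[2,4‑bis(methoxymethoxy)‑3,5‑bis(3‑methylbut‑2‑en‑1‑yl)phenyl]‑3‑[4‑(methoxymethoxy)phenyl]propan‑1‑one F4. The acid methanolysis of step 4 (HCl, MeOH) would then remove all three MOM groups to give 9.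

Step 3. The second coupling at the doubly flanked C3 iodide may stall, protodeiodination may compete, the allyl group may couple through its tertiary terminus (reverse prenyl), or palladium may transfer the allyl group to the aldehyde. The fallback sets out from 3 and comes back at 6; it reverses the polarity, using an aryl nucleophile and prenyl bromide. The aldehyde of 3 would be masked (HC(OMe)3, PPTS cat., MeOH) as 1‑(dimethoxymethyl)‑3,5‑diiodo‑2,4‑bis(methoxymethoxy)benzene F5. Double iodine–lithium exchange (t‑BuLi, 4.2 equiv, THF, −78 °C) should give the OMOM‑stabilised [5‑(dimethoxymethyl)‑2,4‑bis(methoxymethoxy)‑1,3‑phenylene]dilithium F6. Transmetalation with CuBr·SMe2 and SN2 alkylation with 1‑bromo‑3‑methylbut‑2‑ene should give 1‑(dimethoxymethyl)‑2,4‑bis(methoxymethoxy)‑3,5‑bis(3‑methylbut‑2‑en‑1‑yl)benzene F7. Aqueous HCl in MeOH would then cleave the acetal and both MOM ethers in one operation to give 6.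

Step 4. A freed phenol may cyclise under acid onto the neighbouring prenyl alkene (2,2‑dimethylchroman formation), or methanol or water may add across the alkenes before the hindered C4 MOM ether is fully cleaved. The fallback sets out from 2 and comes back at 6; it replaces the acid‑labile protecting group by a base‑labile one, so the prenylated ring never meets acid. Acetylation of 2 (Ac2O, pyridine, DMAP cat.) should give 4‑formyl‑2,6‑diiodo‑1,3‑phenylene diacetate F8. Fluoride‑free Stille coupling with 4 (Pd(PPh3)4, toluene/DMF, 90 °C) should give 4‑formyl‑2,6‑bis(3‑methylbut‑2‑en‑1‑yl)‑1,3‑phenylene diacetate F9. Methanolysis (K2CO3, MeOH, rt) would release 6.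

**Further compounds**
F1 | step 5 | 1‑(2‑bromoethyl)‑4‑(methoxymethoxy)benzene | COCOc1ccc(CCBr)cc1
F2 | step 5 | {2‑[4‑(methoxymethoxy)phenyl]ethyl}magnesium bromide | COCOc1ccc(CC[Mg]Br)cc1
F3 | step 5 | 1‑[2,4‑bis(methoxymethoxy)‑3,5‑bis(3‑methylbut‑2‑en‑1‑yl)phenyl]‑3‑[4‑(methoxymethoxy)phenyl]propan‑1‑ol (racemic) | COCOc1ccc(CCC(O)c2cc(CC=C(C)C)c(OCOC)c(CC=C(C)C)c2OCOC)cc1
F4 | step 5 | 1‑[2,4‑bis(methoxymethoxy)‑3,5‑bis(3‑methylbut‑2‑en‑1‑yl)phenyl]‑3‑[4‑(methoxymethoxy)phenyl]propan‑1‑one | COCOc1ccc(CCC(=O)c2cc(CC=C(C)C)c(OCOC)c(CC=C(C)C)c2OCOC)cc1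
F5 | step 3 | 1‑(dimethoxymethyl)‑3,5‑diiodo‑2,4‑bis(methoxymethoxy)benzene | COC(OC)c1cc(I)c(OCOC)c(I)c1OCOC
F6 | step 3 | [5‑(dimethoxymethyl)‑2,4‑bis(methoxymethoxy)‑1,3‑phenylene]dilithium | COC(OC)c1cc([Li])c(OCOC)c([Li])c1OCOC
F7 | step 3 | 1‑(dimethoxymethyl)‑2,4‑bis(methoxymethoxy)‑3,5‑bis(3‑methylbut‑2‑en‑1‑yl)benzene | COC(OC)c1cc(CC=C(C)C)c(OCOC)c(CC=C(C)C)c1OCOC
F8 | step 4 | 4‑formyl‑2,6‑diiodo‑1,3‑phenylene diacetate | CC(=O)Oc1c(I)cc(C=O)c(OC(C)=O)c1I
F9 | step 4 | 4‑formyl‑2,6‑bis(3‑methylbut‑2‑en‑1‑yl)‑1,3‑phenylene diacetate | CC(=O)Oc1c(CC=C(C)C)cc(C=O)c(OC(C)=O)c1CC=C(C)C
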